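## Retrosynthetic overview

1. Target 22 ⇐ triketone 20 by a new reductive cyclisation (O–C-1 bond, dihydropyran ring closed last, C-1 set by hydride delivery); 20 ⇐ alkyne 19 (masked 1,2-diketone).
2. 19 ⇐ chloro ketone 9 + metallated chromone 16: 1,2-addition, then semipinacol ring contraction (cyclohexane → cyclopentane, forms the C-1–chromone bond, sets C-7a by inversion).
3. 9 ⇐ (S)-3-methylcyclohexanone 2 (asymmetric conjugate addition to cyclohexenone), then enaminone, ethylidene ketone, conjugate alkynylation with 4-methylpent-1-yne, α-chlorination.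
4. 16 ⇐ 4-hydroxy-5-methylcoumarin 15 ⇐ methyl 6-methylsalicylate 13 ⇐ methyl acetoacetate + crotonaldehyde.
5. Ring order: benzene ring, then pyranone ring of the chromone; carbocycle built as a cyclohexanone and contracted to the cyclopentane; dihydropyran last.

Assumption: the side-chain methine next to the alkyne (later C-4) is carried as a mixture of both configurations and is written without a stereodescriptor in the SMILES, because it becomes sp2 in the last step.

## Route

Step 1
Reactants: 1 cyclohex-2-en-1-one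
Product: 2 (S)-3-methylcyclohexan-1-one
Conditions: Me2Zn (1.5 equiv), Cu(OTf)2 (2 mol%), binaphthol-derived bis(1-phenylethyl)amine phosphoramidite (4 mol%, the enantiomer that gives the S ketone), toluene, −30 °C; aq NH4Cl
Reagents that add atoms: dimethylzinc, C[Zn]C
Why: Copper-catalysed asymmetric conjugate addition to a cyclic enone is well established for cyclohexenone, and the chiral copper–phosphoramidite complex selects the enone face so that the methyl-bearing centre (later C-7) is S.

Step 2
Reactants: 2 (S)-3-methylcyclohexan-1-one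
Product: 3 (S,E)-2-[(dimethylamino)methylidene]-5-methylcyclohexan-1-one
Conditions: Me2NCH(OMe)2 (3 equiv), neat, 100 °C, MeOH distilled off
Reagents that add atoms: N,N-dimethylformamide dimethyl acetal, COC(OC)N(C)C
Why: Enaminone formation with an amide acetal is reversible and should favour the less hindered α-methylene remote from the methyl branch, and the stereocentre is β to the carbonyl and cannot epimerise.

Step 3
Reactants: 3 (S,E)-2-[(dimethylamino)methylidene]-5-methylcyclohexan-1-one
Product: 4 (S,E)-2-ethylidene-5-methylcyclohexan-1-one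
Conditions: MeLi (1.1 equiv), THF, −78 → −20 °C; aq NH4Cl
Reagents that add atoms: methyllithium, [Li]C
Why: Addition–elimination on the vinylogous amide (1,4-addition of the organolithium, loss of LiNMe2) gives the exocyclic s-cis enone, E for steric reasons.

Step 4
Reactants: 4 (S,E)-2-ethylidene-5-methylcyclohexan-1-one; 5 4-methylpent-1-yne
Product: 7 (2R,5S)-5-methyl-2-[(2RS)-6-methylhept-3-yn-2-yl]cyclohexan-1-one, via alkynyldimethylalane 6 (not isolated)
Conditions: 5, Me3Al (1.0 equiv), Et3N (10 mol%), heptane, 60 °C; then 4, Et2O, 0 °C → rt; 1 M HCl; NaOMe (0.1 equiv), MeOH, rt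
Reagents that add atoms: none
Why: Conjugate alkynylation of an s-cis enone by an alkynylalane (Hooz-type 1,4-addition through a six-membered O–Al–C≡C transition state) forms the C-4a–C-4 bond, and base equilibration puts the side chain equatorial, trans to the ring methyl (menthone-like, about 4:1 expected, minor isomer separated and recycled).

Step 5
Reactants: 7 (2R,5S)-5-methyl-2-[(2RS)-6-methylhept-3-yn-2-yl]cyclohexan-1-one
Product: 9 (2R,3S,6R)-2-chloro-3-methyl-6-[(2RS)-6-methylhept-3-yn-2-yl]cyclohexan-1-one, via lithium enolate 8 (not isolated)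
Conditions: LDA (1.05 equiv), THF, −78 °C; NCS (1.1 equiv), −78 °C; aq NH4Cl
Reagents that add atoms: N-chlorosuccinimide, ClN1C(=O)CCC1=O
Why: Kinetic deprotonation takes the less substituted α-carbon and electrophilic chlorination of the enolate occurs anti to the neighbouring methyl (as in trans-selective trapping of 3-substituted cyclohexanone enolates), giving the all-equatorial chloro ketone.

Step 6
Reactants: 10 methyl 3-oxobutanoate; 11 (E)-but-2-enal
Product: 12 methyl 6-methyl-2-oxocyclohex-3-ene-1-carboxylate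
Conditions: NaOMe (0.1 equiv), MeOH, −10 °C → rt; then HCl (g), 0 °C
Reagents that add atoms: none
Why: Michael addition of the acetoacetate to crotonaldehyde followed by intramolecular aldol condensation (Robinson-type annulation, the classical entry to 6-methylsalicylates) places the methyl next to the ester-bearing carbon.

Step 7
Reactants: 12 methyl 6-methyl-2-oxocyclohex-3-ene-1-carboxylate
Product: 13 methyl 2-hydroxy-6-methylbenzoate
Conditions: DDQ (1.2 equiv), 1,4-dioxane, 100 °C
Reagents that add atoms: none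
Why: Dehydrogenative aromatisation of the cyclohexenone β-keto ester is driven by formation of the hydrogen-bonded salicylate.

Step 8
Reactants: 13 methyl 2-hydroxy-6-methylbenzoate
Product: 14 methyl 2-acetoxy-6-methylbenzoate
Conditions: Ac2O (1.5 equiv), pyridine, DMAP (5 mol%), rt
Reagents that add atoms: acetic anhydride, CC(=O)OC(C)=O
Why: Standard DMAP-catalysed O-acetylation of a phenol.

Step 9
Reactants: 14 methyl 2-acetoxy-6-methylbenzoate
Product: 15 4-hydroxy-5-methyl-2H-chromen-2-one
Conditions: LiN(SiMe3)2 (2.2 equiv), THF, −78 °C → rt; 1 M HCl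
Reagents that add atoms: none
Why: Intramolecular Claisen (Dieckmann-type) condensation of the acetate enolate onto the neighbouring ester closes the pyranone ring and is driven by deprotonation of the acidic 4-hydroxycoumarin.

Step 10
Reactants: 15 4-hydroxy-5-methyl-2H-chromen-2-one
Product: 16 2-methoxy-5-methyl-4H-chromen-4-one
Conditions: MeOTf (1.3 equiv), CH2Cl2, rt; aq NaHCO3
Reagents that add atoms: methyl trifluoromethanesulfonate, COS(=O)(=O)C(F)(F)F
Why: A hard methylating agent alkylates the neutral 4-hydroxy-2-pyranone at the carbonyl oxygen remote from the mobile proton (Beak-type regiospecific methylation), which gives the 2-methoxychromone and not the 4-methoxycoumarin.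

Step 11
Reactants: 9 (2R,3S,6R)-2-chloro-3-methyl-6-[(2RS)-6-methylhept-3-yn-2-yl]cyclohexan-1-one; 16 2-methoxy-5-methyl-4H-chromen-4-one
Product: 19 (2-methoxy-5-methyl-4-oxo-4H-chromen-3-yl){(1R,2R,5S)-5-methyl-2-[(2RS)-6-methylhept-3-yn-2-yl]cyclopentyl}methanone, via chromonylmagnesium chloride 17 (not isolated), via chlorohydrin magnesium alkoxide 18 (not isolated)
Conditions: 16, TMPMgCl·LiCl (1.1 equiv), THF, −40 °C; LaCl3·2LiCl (1.0 equiv); 9, −40 → 0 °C; then toluene, 70 °C; aq NH4Cl
Reagents that add atoms: none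
Why: Carbonyl-directed magnesiation at C-3, 1,2-addition to the ketone and Tiffeneau-type semipinacol rearrangement of the chlorohydrin alkoxide, in which the equatorial C–Cl bond (locked by three equatorial substituents) is antiperiplanar to the C-1–C-6 ring bond, so that carbon migrates with retention to the chlorine-bearing carbon, which is inverted, giving from either carbinol epimer the cyclopentyl ketone with the acyl group trans to methyl and cis to the side chain.

Step 12
Reactants: 19 (2-methoxy-5-methyl-4-oxo-4H-chromen-3-yl){(1R,2R,5S)-5-methyl-2-[(2RS)-6-methylhept-3-yn-2-yl]cyclopentyl}methanone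
Product: 20 (2RS)-2-[(1R,2R,3S)-2-(2-methoxy-5-methyl-4-oxo-4H-chromene-3-carbonyl)-3-methylcyclopentyl]-6-methylheptane-3,4-dione
Conditions: RuCl3·3H2O (2 mol%), NaIO4 (2.5 equiv), NaHCO3, MgSO4, EtOAc/MeCN/H2O, 0 °C, 20 min
Reagents that add atoms: sodium periodate, [Na+].[O-]I(=O)(=O)=O
Why: Catalytic RuO4 oxidation converts dialkyl alkynes into 1,2-diketones under buffered conditions, and the electron-poor chromone, the aryl ketone and the stereocentres should be left alone in the short reaction time.

Step 13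
Reactants: 20 (2RS)-2-[(1R,2R,3S)-2-(2-methoxy-5-methyl-4-oxo-4H-chromene-3-carbonyl)-3-methylcyclopentyl]-6-methylheptane-3,4-dione
Product: 22 3-[(1S,4aS,7S,7aR)-4,7-dimethyl-3-(3-methylbutanoyl)-1,4a,5,6,7,7a-hexahydrocyclopenta[c]pyran-1-yl]-2-methoxy-5-methyl-4H-chromen-4-one, via cyclic silyl ketal 21 (not isolated)
Conditions: Me3SiOTf (1.2 equiv), CH2Cl2, −78 °C, 30 min; then Et3SiH (3 equiv), −78 → −40 °C; aq NaHCO3
Reagents that add atoms: none
Why: Proposed new method: a reductive enol-etherification in which the silyl-activated chromonyl ketone (cation stabilised by the 2-methoxychromone) is attacked by the nearer carbonyl oxygen of the 1,2-diketone to close the six-membered ring, loss of the C-4 proton gives the acyl enol ether 21 (too electron-poor to be protonated or reduced, and both side-chain epimers converge here), and renewed ionisation at C-1 followed by hydride transfer from Et3SiH to the convex face (the face of H-4a and H-7a, the other face being blocked by C-7 and H-7) sets C-1 as S; the closest known reactions are the Et3SiH/Me3SiOTf reductive etherification of ketones, the reductive cyclisation of 1,5-diketones and hydroxy ketones to 2,6-disubstituted tetrahydropyrans, and the silane reduction of C-aryl lactols.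

## Compound list

1 | cyclohex-2-en-1-one | O=C1C=CCCC1 | starting material
2 | (S)-3-methylcyclohexan-1-one | C[C@H]1CCCC(=O)C1 | intermediate
3 | (S,E)-2-[(dimethylamino)methylidene]-5-methylcyclohexan-1-one | C[C@H]1CC/C(=C\N(C)C)C(=O)C1 | intermediate
4 | (S,E)-2-ethylidene-5-methylcyclohexan-1-one | C[C@H]1CC/C(=C\C)C(=O)C1 | intermediate
5 | 4-methylpent-1-yne | C#CCC(C)C | starting material
6 | dimethyl(4-methylpent-1-yn-1-yl)aluminium (formed in the flask) | C[Al](C)C#CCC(C)C | intermediate
7 | (2R,5S)-5-methyl-2-[(2RS)-6-methylhept-3-yn-2-yl]cyclohexan-1-one | C[C@H]1CC[C@H](C(C)C#CCC(C)C)C(=O)C1 | intermediate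
8 | lithium (3S,6R)-3-methyl-6-[(2RS)-6-methylhept-3-yn-2-yl]cyclohex-1-en-1-olate (formed in the flask) | C[C@H]1CC[C@H](C(C)C#CCC(C)C)C(O[Li])=C1 | intermediate
9 | (2R,3S,6R)-2-chloro-3-methyl-6-[(2RS)-6-methylhept-3-yn-2-yl]cyclohexan-1-one | C[C@H]1CC[C@H](C(C)C#CCC(C)C)C(=O)[C@@H]1Cl | intermediate
10 | methyl 3-oxobutanoate | COC(=O)CC(C)=O | starting material
11 | (E)-but-2-enal | C/C=C/C=O | starting material
12 | methyl 6-methyl-2-oxocyclohex-3-ene-1-carboxylate (racemic, both diastereomers) | COC(=O)C1C(C)CC=CC1=O | intermediate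
13 | methyl 2-hydroxy-6-methylbenzoate | COC(=O)c1c(C)cccc1O | intermediate
14 | methyl 2-acetoxy-6-methylbenzoate | COC(=O)c1c(C)cccc1OC(C)=O | intermediate
15 | 4-hydroxy-5-methyl-2H-chromen-2-one | Cc1cccc2oc(=O)cc(O)c12 | intermediate
16 | 2-methoxy-5-methyl-4H-chromen-4-one | COc1cc(=O)c2c(C)cccc2o1 | intermediate
17 | chloro(2-methoxy-5-methyl-4-oxo-4H-chromen-3-yl)magnesium (formed in the flask) | COc1oc2cccc(C)c2c(=O)c1[Mg]Cl | intermediate
18 | chloromagnesium (2R,3S,6R)-2-chloro-1-(2-methoxy-5-methyl-4-oxo-4H-chromen-3-yl)-3-methyl-6-[(2RS)-6-methylhept-3-yn-2-yl]cyclohexan-1-olate (either configuration at C-1; formed in the flask) | C[C@H]1CC[C@H](C(C)C#CCC(C)C)C(O[Mg]Cl)(c2c(OC)oc3cccc(C)c3c2=O)[C@@H]1Cl | intermediate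
19 | (2-methoxy-5-methyl-4-oxo-4H-chromen-3-yl){(1R,2R,5S)-5-methyl-2-[(2RS)-6-methylhept-3-yn-2-yl]cyclopentyl}methanone | COc1oc2cccc(C)c2c(=O)c1C(=O)[C@@H]1[C@@H](C)CC[C@@H]1C(C)C#CCC(C)C | intermediate
20 | (2RS)-2-[(1R,2R,3S)-2-(2-methoxy-5-methyl-4-oxo-4H-chromene-3-carbonyl)-3-methylcyclopentyl]-6-methylheptane-3,4-dione | COc1oc2cccc(C)c2c(=O)c1C(=O)[C@@H]1[C@@H](C)CC[C@@H]1C(C)C(=O)C(=O)CC(C)C | intermediate
21 | 3-[(4aS,7S,7aR)-4,7-dimethyl-3-(3-methylbutanoyl)-1-(trimethylsilyloxy)-1,4a,5,6,7,7a-hexahydrocyclopenta[c]pyran-1-yl]-2-methoxy-5-methyl-4H-chromen-4-one (either configuration at C-1; formed in the flask) | COc1oc2cccc(C)c2c(=O)c1C1(O[Si](C)(C)C)OC(C(=O)CC(C)C)=C(C)[C@H]2CC[C@H](C)[C@H]21 | intermediate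
22 | 3-[(1S,4aS,7S,7aR)-4,7-dimethyl-3-(3-methylbutanoyl)-1,4a,5,6,7,7a-hexahydrocyclopenta[c]pyran-1-yl]-2-methoxy-5-methyl-4H-chromen-4-one | COc1oc2cccc(C)c2c(=O)c1[C@H]1OC(C(=O)CC(C)C)=C(C)[C@H]2CC[C@H](C)[C@H]21 | target

## Step count and risks

Total step count: 13. Longest linear sequence: 8 steps (steps 1–5 then 11–13; the chromone branch, steps 6–10 then 11–13, is equally long).

The three steps most likely to fail:

Step 11 (addition and semipinacol ring contraction). The ketone of 9 is flanked by two substituted carbons, so the stabilised chromonyl Grignard reagent may enolise it instead of adding, and the chloride may need more forcing conditions to leave. The fallback sets out from 7 and comes back at 19, and replaces the semipinacol by a Wolff ring contraction. Ketone 7 is deprotonated at the α-methylene (LiN(SiMe3)2, THF, −78 °C) and acylated with CF3CO2CH2CF3 to give the trifluoroacetyl ketone F1. Deacylative diazo transfer (MsN3, Et3N, MeCN, H2O) gives the α-diazo ketone F2. Irradiation (300 nm, THF, MeNHOMe) gives the ring-contracted ketene F3, which is trapped as the Weinreb amide F4; C-7a is set by kinetic protonation anti to the side chain and the epimer is removed. Acylation of 17 with F4 (THF, −20 → 0 °C) gives 19.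

Step 12 (alkyne to 1,2-diketone). RuO4 may over-oxidise to carboxylic acids or attack the aryl methyl group. The fallback sets out from 19 and comes back at 20. Semihydrogenation (H2, Pd on CaCO3 poisoned with Pb(OAc)2, quinoline) gives the Z-alkene F5, dihydroxylation (OsO4 2 mol%, N-methylmorpholine N-oxide) gives the diol F6, and double oxidation with Dess–Martin periodinane gives 20.

Step 13 (proposed new reductive cyclisation). Three things can go wrong: the acyclic cation may be reduced before ring closure (giving the deoxygenated or C-1-epimeric product); the product may re-ionise at C-1 under the Lewis acid; and C-7a may epimerise through a 4H-pyran. The fallback uses known chemistry, sets out from 19 and comes back at 22. Reagent-controlled reduction of the ketone (2-methyl-CBS-oxazaborolidine, using the enantiomer that sets C-1 as S; BH3·SMe2; chromonyl as the large group) gives the S carbinol F7. Silylation (Et3SiOTf, 2,6-lutidine) gives the silyl ether F8, and the buffered RuCl3/NaIO4 oxidation of step 12 gives the silyloxy diketone F9. Acid (TsOH·H2O, MeOH; then toluene, 4 Å sieves, 60 °C) removes the silyl group to the hydroxy diketone F10, which closes to the hemiketal and dehydrates to 22 with C-1 unchanged.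

Further compounds

F1 | step 11 | (3S,6R)-3-methyl-6-[(2RS)-6-methylhept-3-yn-2-yl]-2-(trifluoroacetyl)cyclohexan-1-one | C[C@H]1CC[C@H](C(C)C#CCC(C)C)C(=O)C1C(=O)C(F)(F)F
F2 | step 11 | (3S,6R)-2-diazo-3-methyl-6-[(2RS)-6-methylhept-3-yn-2-yl]cyclohexan-1-one | C[C@H]1CC[C@H](C(C)C#CCC(C)C)C(=O)C1=[N+]=[N-]
F3 | step 11 | {(2S,5R)-2-methyl-5-[(2RS)-6-methylhept-3-yn-2-yl]cyclopentylidene}methanone | O=C=C1[C@@H](C)CC[C@@H]1C(C)C#CCC(C)C
F4 | step 11 | (1R,2R,5S)-N-methoxy-N,5-dimethyl-2-[(2RS)-6-methylhept-3-yn-2-yl]cyclopentane-1-carboxamide | CON(C)C(=O)[C@@H]1[C@@H](C)CC[C@@H]1C(C)C#CCC(C)C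
F5 | step 12 | (2-methoxy-5-methyl-4-oxo-4H-chromen-3-yl){(1R,2R,5S)-5-methyl-2-[(2RS,3Z)-6-methylhept-3-en-2-yl]cyclopentyl}methanone | COc1oc2cccc(C)c2c(=O)c1C(=O)[C@@H]1[C@@H](C)CC[C@@H]1C(C)/C=C\CC(C)C
F6 | step 12 | {(1R,2R,5S)-2-[3,4-dihydroxy-6-methylheptan-2-yl]-5-methylcyclopentyl}(2-methoxy-5-methyl-4-oxo-4H-chromen-3-yl)methanone (syn diol, diastereomer mixture) | COc1oc2cccc(C)c2c(=O)c1C(=O)[C@@H]1[C@@H](C)CC[C@@H]1C(C)C(O)C(O)CC(C)C
F7 | step 13 | 3-[(S)-hydroxy{(1R,2R,5S)-5-methyl-2-[(2RS)-6-methylhept-3-yn-2-yl]cyclopentyl}methyl]-2-methoxy-5-methyl-4H-chromen-4-one | COc1oc2cccc(C)c2c(=O)c1[C@@H](O)[C@@H]1[C@@H](C)CC[C@@H]1C(C)C#CCC(C)C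
F8 | step 13 | 2-methoxy-5-methyl-3-[(S)-{(1R,2R,5S)-5-methyl-2-[(2RS)-6-methylhept-3-yn-2-yl]cyclopentyl}(triethylsilyloxy)methyl]-4H-chromen-4-one | COc1oc2cccc(C)c2c(=O)c1[C@@H](O[Si](CC)(CC)CC)[C@@H]1[C@@H](C)CC[C@@H]1C(C)C#CCC(C)C
F9 | step 13 | (2RS)-2-{(1S,2R,3S)-2-[(S)-(2-methoxy-5-methyl-4-oxo-4H-chromen-3-yl)(triethylsilyloxy)methyl]-3-methylcyclopentyl}-6-methylheptane-3,4-dione | COc1oc2cccc(C)c2c(=O)c1[C@@H](O[Si](CC)(CC)CC)[C@@H]1[C@@H](C)CC[C@@H]1C(C)C(=O)C(=O)CC(C)C
F10 | step 13 | (2RS)-2-{(1S,2R,3S)-2-[(S)-hydroxy(2-methoxy-5-methyl-4-oxo-4H-chromen-3-yl)methyl]-3-methylcyclopentyl}-6-methylheptane-3,4-dione | COc1oc2cccc(C)c2c(=O)c1[C@@H](O)[C@@H]1[C@@H](C)CC[C@@H]1C(C)C(=O)C(=O)CC(C)C
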